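**Retrosynthetic overview**

1. The O7 benzoate is put on last; before that, four methoxymethyl (MOM) ethers are removed from a cyclohexene that already carries the O5 benzoate.
2. The only ring, the C1–C6 cyclohexene, is opened at C1=C2: ring-closing metathesis of an acyclic 1,7-diene is the single ring-forming event.
3. The C5–C6 bond is then cut: a γ-alkoxyallylborane carrying C6, C1 and C7 is added to a C2–C5 enal made from D-arabinose (target C4 and C3 are arabinose C2 and C3).
4. The feature used: C6, C1 and C7, with a =CH2 that metathesis later removes, make up a 2-methylidenepropane-1,3-diol unit with two interchangeable oxygenated arms. The C5 hydroxyl, site of the secondary benzoate, is the only hydroxyl the coupling leaves free.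
5. Starting materials: D-arabinose, 2-methylidenepropane-1,3-diol, chloromethyl methyl ether.

Key step: step 6

Assumptions: the furanosides 2, 3 and 5 are carried as the anomeric mixture, since the anomeric carbon becomes the aldehyde carbon in step 4. Locants C1–C7 in the explanations are those of the target: C1 is the ring carbon bearing C7H2OBz, C2 the ring alkene CH, C3–C6 the oxygenated ring carbons. In the open-chain octadienes the locants 3–6 coincide with these.

Step 1
Reactants: 1 D-arabinose
Product: 2 methyl D-arabinofuranoside (anomeric mixture)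
Conditions: HCl (cat.), MeOH, rt, 4 h; NaHCO3 quench
Reagents that add atoms: methanol, CO
Why: Fischer glycosidation under kinetic control should give the five-membered furanosides first, leaving C2–C4 untouched.

Step 2
Reactants: 2 methyl D-arabinofuranoside
Product: 3 methyl 5-deoxy-5-iodo-D-arabinofuranoside
Conditions: I2, PPh3, imidazole, THF, 65 °C
Reagents that add atoms: iodine, II
Why: In this Garegg–Samuelsson (Appel-type) iodination the primary alkoxyphosphonium is displaced by iodide far faster than either secondary one, so only O5 should be replaced.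

Step 3
Reactants: 3 methyl 5-deoxy-5-iodo-D-arabinofuranoside; 4 chloromethyl methyl ether
Product: 5 methyl 5-deoxy-5-iodo-2,3-bis-O-(methoxymethyl)-D-arabinofuranoside
Conditions: MOMCl (3 equiv), i-Pr2NEt, n-Bu4NI (cat.), CH2Cl2, 0 °C → rt
Reagents that add atoms: chloromethyl methyl ether (second equivalent of 4), COCCl
Why: O-alkylation of the two secondary hydroxyls, each by one molecule of the α-chloro ether, under a hindered amine base is mild enough to leave the primary iodide and the glycoside intact.

Step 4
Reactants: 5 methyl 5-deoxy-5-iodo-2,3-bis-O-(methoxymethyl)-D-arabinofuranoside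
Product: 6 (2S,3R)-2,3-bis(methoxymethoxy)pent-4-enal
Conditions: Zn dust (activated), THF/H2O 4:1, ultrasound, 40 °C
Reagents that add atoms: none
Why: In the Bernet–Vasella reductive fragmentation zinc inserts into the C–I bond, β-elimination expels the ring oxygen to form the terminal alkene, and the resulting hemiacetal collapses to the aldehyde with loss of methanol; both stereocentres are carried over unchanged under these near-neutral conditions.

Step 5
Reactants: 7 2-methylidenepropane-1,3-diol; 4 chloromethyl methyl ether
Product: 8 3-(methoxymethoxy)-2-[(methoxymethoxy)methyl]prop-1-ene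
Conditions: MOMCl (2.5 equiv), i-Pr2NEt, CH2Cl2, 0 °C → rt
Reagents that add atoms: chloromethyl methyl ether (second equivalent of 4), COCCl
Why: Double MOM etherification of a primary allylic diol, one molecule of the chloro ether per hydroxyl, is routine and gives a symmetric bis-ether with two equivalent arms.

Step 6
Reactants: 8 3-(methoxymethoxy)-2-[(methoxymethoxy)methyl]prop-1-ene; 9 (+)-B-methoxydiisopinocampheylborane, (+)-Ipc2BOMe; 6 (2S,3R)-2,3-bis(methoxymethoxy)pent-4-enal
Product: 14 (3R,4R,5R,6S)-3,4,6-tris(methoxymethoxy)-7-[(methoxymethoxy)methyl]octa-1,7-dien-5-ol, via allyllithium 10 (not isolated), via borate complex 11 (not isolated), via allylborane 12 (not isolated), via borinate 13 (not isolated)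
Conditions: 8 (1.5 equiv), sec-BuLi (1.4 equiv), THF, −78 °C; 9 (1.4 equiv), −78 °C; BF3·OEt2 (1.8 equiv), then 6 (1.0 equiv), −78 °C → rt; NaOH, H2O2, H2O, 0 °C → rt
Reagents that add atoms: none
Why: Proposed new method: sec-BuLi should remove one of the four equivalent allylic protons next to oxygen to give the internally chelated allyllithium 10 with oxygen cis to the CH2 terminus, (+)-Ipc2BOMe should capture it at that terminus (11), BF3·OEt2 should strip methoxide to give allylborane 12, and 12 should add to aldehyde 6 with allylic transposition through a six-membered chair (Zimmerman–Traxler) transition state, forming C5–C6 and leaving the 1,1-disubstituted C1=CH2 alkene; the closest known reaction is the Brown γ-alkoxyallylboration with the unsubstituted (Z)-γ-(methoxymethoxy)allyldiisopinocampheylborane, and 2-substituted (methallyl) diisopinocampheylboranes are known separately, but the combination in a 2-(alkoxymethyl)-γ-alkoxy reagent is not. No ring is closed. C5 and C6 are set together: with OMOM cis to CH2B (axial in the chair) and the aldehyde substituent equatorial the 5,6-threo pair results, and the (+)-isopinocampheyl groups (from (−)-α-pinene) direct the allyl unit to the Re face of the aldehyde, giving 5R and 6S. The Re face is also the one the α-alkoxy aldehyde prefers on its own (Felkin–Anh/Cornforth, 4,5-erythro), so reagent and substrate control are matched. The step needs bond formation at the oxygen-bearing carbon of the allyl unit, which is secured by boron sitting on the unsubstituted CH2 terminus and delivery with allyl inversion; it also needs 12 to be used at −78 °C before a 1,3-boron shift can scramble its geometry. The two identical arms of 8 make it irrelevant which arm is deprotonated: one becomes C6 and the other C7.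

Step 7
Reactants: 14 (3R,4R,5R,6S)-3,4,6-tris(methoxymethoxy)-7-[(methoxymethoxy)methyl]octa-1,7-dien-5-ol
Product: 15 (3R,4S,5R,6S)-3,4,6-tris(methoxymethoxy)-7-[(methoxymethoxy)methyl]octa-1,7-dien-5-yl benzoate
Conditions: BzCl, pyridine, DMAP (cat.), CH2Cl2, 0 °C → rt
Reagents that add atoms: benzoyl chloride, O=C(Cl)c1ccccc1
Why: DMAP-catalysed acylation of the only free hydroxyl (O5) places the secondary benzoate without any regiochemical question.

Step 8
Reactants: 15 (3R,4S,5R,6S)-3,4,6-tris(methoxymethoxy)-7-[(methoxymethoxy)methyl]octa-1,7-dien-5-yl benzoate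
Product: 16 (3R,4S,5R,6S)-3,4,6-tris(methoxymethoxy)-1-[(methoxymethoxy)methyl]cyclohex-1-en-5-yl benzoate (target locants)
Conditions: second-generation Grubbs catalyst (H2IMes)(PCy3)Cl2Ru=CHPh (5 mol %), CH2Cl2 (degassed, 5 mM), 40 °C
Reagents that add atoms: none
Why: In this ring-closing metathesis the ruthenium carbene should form at the monosubstituted alkene and close onto the 1,1-disubstituted alkene, giving the six-membered ring with a trisubstituted C1=C2 bond and loss of ethene, a closure well established for protected polyoxygenated 1,7-dienes; no stereocentre is touched.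

Step 9
Reactants: 16 (3R,4S,5R,6S)-3,4,6-tris(methoxymethoxy)-1-[(methoxymethoxy)methyl]cyclohex-1-en-5-yl benzoate
Product: 17 (3R,4S,5R,6S)-3,4,6-trihydroxy-1-(hydroxymethyl)cyclohex-1-en-5-yl benzoate
Conditions: HCl (1.25 M in MeOH), 0 °C → rt
Reagents that add atoms: none
Why: Acid-catalysed transacetalisation to methanol should release all four hydroxyls as dimethoxymethane is formed, while a benzoate ester is only slowly attacked by methanolic HCl at room temperature.

Step 10
Reactants: 17 (3R,4S,5R,6S)-3,4,6-trihydroxy-1-(hydroxymethyl)cyclohex-1-en-5-yl benzoate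
Product: 18 [(3R,4S,5R,6S)-5-(benzoyloxy)-3,4,6-trihydroxycyclohex-1-en-1-yl]methyl benzoate (CNP0198957.1)
Conditions: BzCl (1.05 equiv), 2,4,6-collidine, CH2Cl2, −40 °C → −20 °C
Reagents that add atoms: benzoyl chloride, O=C(Cl)c1ccccc1
Why: The unhindered primary allylic hydroxyl should be acylated much faster than the three secondary ones with one equivalent of acid chloride and a weak hindered base at low temperature.

**Compound list**

1 | D-arabinose | O=C[C@@H](O)[C@H](O)[C@H](O)CO | starting material
2 | methyl D-arabinofuranoside (anomeric mixture) | COC1[C@@H](O)[C@H](O)[C@@H](CO)O1 | intermediate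
3 | methyl 5-deoxy-5-iodo-D-arabinofuranoside | COC1[C@@H](O)[C@H](O)[C@@H](CI)O1 | intermediate
4 | chloromethyl methyl ether | COCCl | starting material
5 | methyl 5-deoxy-5-iodo-2,3-bis-O-(methoxymethyl)-D-arabinofuranoside | COC1[C@@H](OCOC)[C@H](OCOC)[C@@H](CI)O1 | intermediate
6 | (2S,3R)-2,3-bis(methoxymethoxy)pent-4-enal | O=C[C@@H](OCOC)[C@H](OCOC)C=C | intermediate
7 | 2-methylidenepropane-1,3-diol | C=C(CO)CO | starting material
8 | 3-(methoxymethoxy)-2-[(methoxymethoxy)methyl]prop-1-ene | C=C(COCOC)COCOC | intermediate
9 | (+)-B-methoxydiisopinocampheylborane, (+)-Ipc2BOMe, from (−)-α-pinene | COB([C@H]1C[C@H]2C[C@@H]([C@@H]1C)C2(C)C)[C@H]1C[C@H]2C[C@@H]([C@@H]1C)C2(C)C | starting material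
10 | [1-(methoxymethoxy)-2-[(methoxymethoxy)methyl]prop-2-en-1-yl]lithium, oxygen cis to the CH2 terminus | [Li+].COCO[CH-]C(=C)COCOC | intermediate (not isolated)
11 | lithium diisopinocampheyl(methoxy){3-(methoxymethoxy)-2-[(methoxymethoxy)methyl]prop-2-en-1-yl}borate, OMOM cis to CH2B | [Li+].CO[B-](C/C(COCOC)=C\OCOC)([C@H]1C[C@H]2C[C@@H]([C@@H]1C)C2(C)C)[C@H]1C[C@H]2C[C@@H]([C@@H]1C)C2(C)C | intermediate (not isolated)
12 | diisopinocampheyl{3-(methoxymethoxy)-2-[(methoxymethoxy)methyl]prop-2-en-1-yl}borane, OMOM cis to CH2B (formally E; the counterpart of the (Z)-γ-alkoxyallyl reagent of the unsubstituted series) | COCO/C=C(\CB([C@H]1C[C@H]2C[C@@H]([C@@H]1C)C2(C)C)[C@H]1C[C@H]2C[C@@H]([C@@H]1C)C2(C)C)COCOC | intermediate (not isolated)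
13 | O5-diisopinocampheylborinate of 14 | C=C(COCOC)[C@H](OCOC)[C@@H](OB([C@H]1C[C@H]2C[C@@H]([C@@H]1C)C2(C)C)[C@H]1C[C@H]2C[C@@H]([C@@H]1C)C2(C)C)[C@@H](OCOC)[C@H](OCOC)C=C | intermediate (not isolated)
14 | (3R,4R,5R,6S)-3,4,6-tris(methoxymethoxy)-7-[(methoxymethoxy)methyl]octa-1,7-dien-5-ol (3,4-threo, 4,5-erythro, 5,6-threo) | C=C(COCOC)[C@H](OCOC)[C@@H](O)[C@@H](OCOC)[C@H](OCOC)C=C | intermediate
15 | (3R,4S,5R,6S)-3,4,6-tris(methoxymethoxy)-7-[(methoxymethoxy)methyl]octa-1,7-dien-5-yl benzoate | C=C(COCOC)[C@H](OCOC)[C@@H](OC(=O)c1ccccc1)[C@@H](OCOC)[C@H](OCOC)C=C | intermediate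
16 | (3R,4S,5R,6S)-3,4,6-tris(methoxymethoxy)-1-[(methoxymethoxy)methyl]cyclohex-1-en-5-yl benzoate | COCOCC1=C[C@@H](OCOC)[C@H](OCOC)[C@H](OC(=O)c2ccccc2)[C@H]1OCOC | intermediate
17 | (3R,4S,5R,6S)-3,4,6-trihydroxy-1-(hydroxymethyl)cyclohex-1-en-5-yl benzoate | OCC1=C[C@@H](O)[C@H](O)[C@H](OC(=O)c2ccccc2)[C@H]1O | intermediate
18 | [(3R,4S,5R,6S)-5-(benzoyloxy)-3,4,6-trihydroxycyclohex-1-en-1-yl]methyl benzoate | O=C(OCC1=C[C@@H](O)[C@H](O)[C@H](OC(=O)c2ccccc2)[C@H]1O)c1ccccc1 | target

**Step count**

Total steps: 10. Longest linear sequence: 9 (steps 1–4 and 6–10).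

**Steps most likely to fail**

Step 6 (Proposed new method). The lithiation of 8 may be followed by Wittig-type rearrangement or loss of alkoxide, and boron may not be captured cleanly at the CH2 terminus. The geometry of 12 may also scramble by 1,3-boron shift, and the extra 2-substituent may lower facial control by the isopinocampheyl groups. The fallback uses known chemistry, sets out from aldehyde 6 and returns at alcohol 14. An auxiliary-controlled syn glycolate aldol makes the C5–C6 bond, and the methylidene and C7 are added afterwards. (R)-4-Benzyl-3-[(methoxymethoxy)acetyl]oxazolidin-2-one F1 (from (R)-4-benzyloxazolidin-2-one, n-BuLi and (methoxymethoxy)acetyl chloride) would be enolised with Bu2BOTf and Et3N in CH2Cl2 at −78 °C and combined with 6. This should give the Evans syn aldol adduct, the N-[3-hydroxy-2,4,5-tris(methoxymethoxy)hept-6-enoyl] imide F2, with the 5,6-threo pair fixed by the (Z)-boron enolate and the auxiliary. Me(MeO)NH·HCl and AlMe3 would exchange the auxiliary for the Weinreb amide, N-methoxy-N-methyl-3-hydroxy-2,4,5-tris(methoxymethoxy)hept-6-enamide F3. Et3SiCl and imidazole would give its 3-O-triethylsilyl ether F4. (Methoxymethoxy)methyllithium (from Bu3SnCH2OCH2OCH3 and n-BuLi, THF, −78 °C) would give the ketone, 1,3,5,6-tetrakis(methoxymethoxy)-4-(triethylsilyloxy)oct-7-en-2-one F5. Wittig methylenation with Ph3P=CH2 (from Ph3PCH3Br and KN(SiMe3)2, THF, −78 → 0 °C) would give the 5-O-triethylsilyl ether of 14 F6. n-Bu4NF in THF would then free O5 and deliver 14.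

Step 9. While four acetals are cleaved under protic acid, the O5 benzoyl group may migrate to the neighbouring cis O4 hydroxyl or be lost by methanolysis. The fallback sets out from 16 and returns at 17, and replaces solvolysis by an aprotic two-stage acetal exchange. Me2BBr in CH2Cl2 at −78 °C would convert each MOM ether into a bromomethyl ether, giving the tetrakis(bromomethyl) ether of 17 F7. This would be poured into THF/aqueous NaHCO3 at 0 °C, where the bromomethyl ethers hydrolyse to the hydroxyls under buffered conditions, so the free hydroxyls are never exposed to acid beside the ester.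

Step 10. Discrimination between the primary and the three secondary hydroxyls may be insufficient, leading to over-benzoylation, or the base may induce migration of the existing benzoate. The fallback sets out from 17 and returns directly at 18, and switches from acyl transfer to activation of the alcohol. A Mitsunobu esterification (benzoic acid, PPh3, diisopropyl azodicarboxylate, THF, 0 °C) reacts by displacement at carbon, which strongly favours the primary C7 position and runs without added base.

**Further compounds**

F1 | step 6 | (R)-4-benzyl-3-[(methoxymethoxy)acetyl]oxazolidin-2-one | COCOCC(=O)N1[C@H](Cc2ccccc2)COC1=O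
F2 | step 6 | (R)-4-benzyl-3-[3-hydroxy-2,4,5-tris(methoxymethoxy)hept-6-enoyl]oxazolidin-2-one (2,3-syn aldol adduct) | O=C1OC[C@@H](Cc2ccccc2)N1C(=O)[C@H](OCOC)[C@@H](O)[C@@H](OCOC)[C@H](OCOC)C=C
F3 | step 6 | N-methoxy-N-methyl-3-hydroxy-2,4,5-tris(methoxymethoxy)hept-6-enamide | CON(C)C(=O)[C@H](OCOC)[C@@H](O)[C@@H](OCOC)[C@H](OCOC)C=C
F4 | step 6 | N-methoxy-N-methyl-2,4,5-tris(methoxymethoxy)-3-(triethylsilyloxy)hept-6-enamide | CON(C)C(=O)[C@H](OCOC)[C@@H](O[Si](CC)(CC)CC)[C@@H](OCOC)[C@H](OCOC)C=C
F5 | step 6 | 1,3,5,6-tetrakis(methoxymethoxy)-4-(triethylsilyloxy)oct-7-en-2-one | COCOCC(=O)[C@H](OCOC)[C@@H](O[Si](CC)(CC)CC)[C@@H](OCOC)[C@H](OCOC)C=C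
F6 | step 6 | 5-O-triethylsilyl ether of 14 | C=C(COCOC)[C@H](OCOC)[C@@H](O[Si](CC)(CC)CC)[C@@H](OCOC)[C@H](OCOC)C=C
F7 | step 9 | 3,4,6-tris(bromomethoxy)-1-[(bromomethoxy)methyl]cyclohex-1-en-5-yl benzoate | BrCOCC1=C[C@@H](OCBr)[C@H](OCBr)[C@H](OC(=O)c2ccccc2)[C@H]1OCBr
F0 | step 10 | none | none
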